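## Retrosynthetic overview

1. Feature: the only ring is the 14-membered carbocycle C1–C14. Its only stereocentre, C14, lies between the allylic ring methylene C1 (next to Z C2=C3) and the exocyclic E C15=C16 olefin. An allylsilane carrying silicon at C16 leaves exactly this array when C14 attacks a C1 allyl cation.
2. The C7 CH2OH group is carried as a methyl ester until the last step. The ester makes C6=C7 too electron-poor to take part in the cationic step.
3. The ring is formed once, by C1–C14 closure of an acyclic (2Z,6E,10E,14Z,16R) C1 diethyl phosphate / C16 silane.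
4. That chain comes from a C7–C8 B-alkyl Suzuki–Miyaura coupling. The partners are a C8–C20 diene-allylsilane and a C1–C7 (Z)-α-bromoenoate made from neryl acetate.
5. The 14Z,16R allylsilane comes from a Zweifel olefination (C15–C16). The partners are an E alkenyl iodide made from geranyl acetate and an (S)-α-silyl boronic ester made from homoprenyl carbamate.

Key step: step 17

Remark: all chain compounds carry the numbering of the target (C14 stereocentre, C1 its allylic ring CH2, C7 the carbon bearing CH2OH, C15–C20 the side chain). Geranyl acetate, neryl acetate, (+)-sparteine and PhMe2Si–Bpin are assumed to be purchasable.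

## Route

Step 1
Reactants: 1 4-methylpent-3-en-1-ol
Product: 2 4-methylpent-3-en-1-yl N,N-diisopropylcarbamate
Conditions: i-Pr2NC(O)Cl, Et3N, CH2Cl2, reflux
Reagents that add atoms: N,N-diisopropylcarbamoyl chloride, CC(C)N(C(C)C)C(=O)Cl
Why: O-carbamoylation of the primary alcohol (acyl substitution) installs the group that directs the lithiation and later leaves, and the trisubstituted olefin is inert.

Step 2
Reactants: 2 4-methylpent-3-en-1-yl N,N-diisopropylcarbamate
Product: 5 (S)-2-[1-(dimethylphenylsilyl)-4-methylpent-3-en-1-yl]-4,4,5,5-tetramethyl-1,3,2-dioxaborolane, via lithiated carbamate 3 (not isolated), via silylboronate complex 4 (not isolated)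
Conditions: s-BuLi, (+)-sparteine, Et2O, −78 °C; PhMe2Si–Bpin, −78 °C → reflux
Reagents that add atoms: 2-(dimethylphenylsilyl)-4,4,5,5-tetramethyl-1,3,2-dioxaborolane, C[Si](C)(c1ccccc1)B1OC(C)(C)C(C)(C)O1
Why: Sparteine-mediated asymmetric deprotonation and lithiation–borylation: s-BuLi/(+)-sparteine removes the pro-R hydrogen next to oxygen, the configurationally stable organolithium 3 adds to boron with retention, and on warming the silyl group of 4 migrates from boron to carbon anti to the leaving carbamate (inversion), which sets the future C16 as the S boronic ester.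

Step 3
Reactants: 6 geranyl acetate
Product: 7 6,7-epoxygeranyl acetate (racemic epoxide)
Conditions: mCPBA (1.0 equiv), CH2Cl2, −20 → 0 °C
Reagents that add atoms: mCPBA, OOC(=O)c1cccc(Cl)c1
Why: Prilezhaev epoxidation should take the remote trisubstituted olefin, because the allylic acetate lowers the nucleophilicity of the 2,3-olefin.

Step 4
Reactants: 7 6,7-epoxygeranyl acetate
Product: 9 (E)-3-methyl-6-oxohex-2-en-1-yl acetate, via diol 8 (not isolated)
Conditions: H5IO6, THF/Et2O, 0 °C
Reagents that add atoms: none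
Why: Acid-mediated opening of the epoxide to diol 8 and Malaprade glycol cleavage in one flask release the C14 aldehyde and acetone without touching the E olefin or the acetate.

Step 5
Reactants: 9 (E)-3-methyl-6-oxohex-2-en-1-yl acetate
Product: 11 (E)-3-methylhept-2-en-6-yn-1-ol, via hydroxy aldehyde 10 (not isolated)
Conditions: dimethyl (1-diazo-2-oxopropyl)phosphonate, K2CO3, MeOH, 0 °C → rt
Reagents that add atoms: dimethyl (1-diazo-2-oxopropyl)phosphonate, COP(=O)(OC)C(=[N+]=[N-])C(C)=O
Why: Seyferth–Gilbert homologation in its Ohira–Bestmann form adds C15 as a terminal alkyne carbon, and the same K2CO3/MeOH medium transesterifies the allylic acetate, so the C9 alcohol is freed without a separate step.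

Step 6
Reactants: 11 (E)-3-methylhept-2-en-6-yn-1-ol
Product: 13 (E)-3-methyloct-2-en-6-yn-1-ol, via dilithio species 12 (not isolated)
Conditions: n-BuLi (2.1 equiv), THF, −78 → 0 °C; MeI (1.1 equiv), −78 °C → rt
Reagents that add atoms: iodomethane, CI
Why: Acetylide alkylation: in the alkoxide–acetylide 12 the carbon nucleophile should take up the single equivalent of MeI, since a lithium alkoxide in THF is methylated much more slowly.

Step 7
Reactants: 13 (E)-3-methyloct-2-en-6-yn-1-ol
Product: 15 (2E,6E)-7-iodo-3-methylocta-2,6-dien-1-ol, via alkenylzirconocene 14 (not isolated)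
Conditions: Cp2Zr(H)Cl (2.5 equiv), THF, rt → 40 °C; I2, 0 °C, dark
Reagents that add atoms: iodine, II
Why: Hydrozirconation–iodination: one equivalent of Cp2Zr(H)Cl is used up by the OH group, syn addition to the alkyne with excess hydride equilibrates zirconium to the less hindered methyl-bearing C15, and iodinolysis with retention gives the E iodide (iodine trans to C13), while the trisubstituted olefin does not react.

Step 8
Reactants: 15 (2E,6E)-7-iodo-3-methylocta-2,6-dien-1-ol
Product: 16 (2E,6E)-7-iodo-3-methylocta-2,6-dienal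
Conditions: MnO2, CH2Cl2, rt
Reagents that add atoms: none
Why: MnO2 oxidation is selective for the allylic alcohol and should leave the enal geometry and the alkenyl iodide unchanged.

Step 9
Reactants: 16 (2E,6E)-7-iodo-3-methylocta-2,6-dienal
Product: 17 (3E,7E)-8-iodo-4-methylnona-1,3,7-triene
Conditions: MePPh3Br, n-BuLi, THF, 0 °C; then 16, −78 → 0 °C
Reagents that add atoms: methyltriphenylphosphonium bromide, C[P+](c1ccccc1)(c1ccccc1)c1ccccc1.[Br-]
Why: Wittig methylenation adds C8 and turns the C9 terminus into a terminal diene, a handle that survives organolithium chemistry and needs no protecting group.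

Step 10
Reactants: 17 (3E,7E)-8-iodo-4-methylnona-1,3,7-triene; 5 (S)-α-silyl boronic ester
Product: 21 [(3E,7Z,9R)-4,8,12-trimethyltrideca-1,3,7,11-tetraen-9-yl]dimethyl(phenyl)silane, via alkenyllithium 18 (not isolated), via alkenylboronate complex 19 (not isolated), via beta-iodo boronic ester 20 (not isolated)
Conditions: t-BuLi (2 equiv), Et2O, −78 °C; 5 (1.2 equiv), THF, −78 °C; I2, THF, −78 °C; NaOMe, MeOH, −78 °C → rt
Reagents that add atoms: none
Why: Zweifel olefination: iodine–lithium exchange keeps the geometry of 17, ate complex 19 is iodinated at C14 with an anti 1,2-shift of C16 from boron to C15 (retention at C16), and methoxide-induced anti elimination of boron and iodide from 20 inverts the olefin geometry, so the E iodide gives the 14Z olefin and the S boronic ester becomes the 16R allylsilane (the descriptor changes by priority only).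

Step 11
Reactants: 22 neryl acetate
Product: 23 6,7-epoxyneryl acetate (racemic epoxide)
Conditions: mCPBA (1.0 equiv), CH2Cl2, −20 → 0 °C
Reagents that add atoms: mCPBA, OOC(=O)c1cccc(Cl)c1
Why: Prilezhaev epoxidation should again prefer the remote olefin over the acetate-deactivated Z 2,3-olefin.

Step 12
Reactants: 23 6,7-epoxyneryl acetate
Product: 25 (Z)-3-methyl-6-oxohex-2-en-1-yl acetate, via diol 24 (not isolated)
Conditions: H5IO6, THF/Et2O, 0 °C
Reagents that add atoms: none
Why: Epoxide hydrolysis to diol 24 and Malaprade cleavage give the C6 aldehyde with the Z C2=C3 olefin of nerol intact.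

Step 13
Reactants: 25 (Z)-3-methyl-6-oxohex-2-en-1-yl acetate
Product: 26 methyl (2Z,6Z)-8-acetoxy-2-bromo-6-methylocta-2,6-dienoate
Conditions: Ph3P=CHCO2Me, NBS, CH2Cl2, −20 °C; then 25, rt
Reagents that add atoms: methyl (triphenylphosphoranylidene)acetate, COC(=O)C=P(c1ccccc1)(c1ccccc1)c1ccccc1; N-bromosuccinimide, O=C1CCC(=O)N1Br
Why: Wittig olefination with the stabilised α-bromo ylide made in the flask should place the C5 chain trans to the ester and cis to bromine, which fixes the later C6=C7 geometry.

Step 14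
Reactants: 26 methyl (2Z,6Z)-8-acetoxy-2-bromo-6-methylocta-2,6-dienoate
Product: 27 methyl (2Z,6Z)-2-bromo-8-hydroxy-6-methylocta-2,6-dienoate
Conditions: K2CO3 (cat.), MeOH, 0 °C
Reagents that add atoms: none
Why: Base-catalysed transesterification removes the allylic acetate before any zerovalent palladium is present, and exchange at the methyl ester in methanol is degenerate.

Step 15
Reactants: 21 diene-allylsilane; 27 methyl (2Z,6Z)-2-bromo-8-hydroxy-6-methylocta-2,6-dienoate
Product: 29 methyl (2Z,6E,10E,14Z,16R)-16-[dimethyl(phenyl)silyl]-1-hydroxy-3,11,15,19-tetramethylicosa-2,6,10,14,18-pentaene-7-carboxylate, via B-alkyl-9-BBN 28 (not isolated)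
Conditions: 9-BBN (1.05 equiv), THF, 0 °C → rt; then 27, PdCl2(dppf), AsPh3, Cs2CO3, DMF/H2O, rt
Reagents that add atoms: none
Why: 9-BBN should add only to the monosubstituted C8=C9 end of the diene (anti-Markovnikov, the trisubstituted olefins being too hindered), and the B-alkyl Suzuki–Miyaura coupling of 28 with the alkenyl bromide goes with retention, so C8 takes the place of bromine cis to C5 and the 6E enoate results.

Step 16
Reactants: 29 hydroxy ester
Product: 30 methyl (2Z,6E,10E,14Z,16R)-1-(diethoxyphosphoryloxy)-16-[dimethyl(phenyl)silyl]-3,11,15,19-tetramethylicosa-2,6,10,14,18-pentaene-7-carboxylate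
Conditions: (EtO)2P(O)Cl, pyridine, CH2Cl2, 0 °C
Reagents that add atoms: diethyl chlorophosphate, CCOP(=O)(Cl)OCC
Why: O-phosphorylation of the primary allylic alcohol under basic conditions gives the ionisable leaving group without disturbing the Z olefin or the acid-sensitive allylsilane.

Step 17
Reactants: 30 allylic phosphate / allylsilane
Product: 33 methyl (2Z,6E,10E,14R)-3,11-dimethyl-14-[(2E)-6-methylhepta-2,5-dien-2-yl]cyclotetradeca-2,6,10-triene-7-carboxylate, via allyl cation 31 (not isolated), via beta-silyl cation 32 (not isolated)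
Conditions: Me3SiOTf (1.2 equiv), 2,6-di-tert-butyl-4-methylpyridine, CH2Cl2, −78 °C, slow addition of 30 to 1 mM final concentration; aq NaHCO3
Reagents that add atoms: none
Why: Proposed new method: silylation of the phosphoryl oxygen by Me3SiOTf makes the C1 phosphate a neutral leaving group, the Z allyl cation 31 is captured at its primary terminus C1 by C14, the γ-carbon of the allylsilane, and the β-silicon-stabilised C15 cation 32 loses its silyl group to triflate, which places the new double bond at C15=C16 only. The closest known reaction types are Lewis-acid couplings of allylsilanes with allyl cations, anti-SE2' reactions of enantioenriched allylsilanes with carbon electrophiles, and Lewis-acid cation–olefin closures of polyprenyl chains to 14-membered rings, but their combination in an end-to-end macrocyclisation has not been shown. The single ring, the carbocycle C1–C14, closes in a 14-exo mode with respect to the C14=C15 π bond (C15 stays outside), and the allyl unit C1–C3 is taken up inside the ring. C14 is controlled by the C16 C–Si centre: the 14Z geometry puts C13 cis to C16, A(1,3) strain therefore holds C16–H in the olefin plane with C–Si perpendicular to it, and attack of C1 anti to silicon on this conformer of the 16R silane gives 14R together with E C15=C16. The step needs chemoselectivity among five π bonds; the C7 ester shuts down the otherwise fast six-ring closure of a neryl-type cation onto C6=C7, the allylsilane is far more nucleophilic than C10=C11 and C18=C19, and C1 is preferred over C3 on steric grounds. Low temperature should preserve the Z allyl geometry, the hindered pyridine removes TfOH that would protodesilylate, and slow addition at high dilution disfavours intermolecular allylation.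

Step 18
Reactants: 33 macrocyclic methyl ester
Product: 34 target CNP0355114.1, (R)-macrocyclic allylic alcohol
Conditions: i-Bu2AlH (DIBAL-H, 2.5 equiv), CH2Cl2, −78 °C; aq potassium sodium tartrate
Reagents that add atoms: none
Why: 1,2-reduction of the α,β-unsaturated methyl ester by i-Bu2AlH gives the C7 CH2OH group without touching the five olefins or C14.

## Compound list

1 | 4-methylpent-3-en-1-ol | CC(C)=CCCO | starting material
2 | 4-methylpent-3-en-1-yl N,N-diisopropylcarbamate | CC(C)=CCCOC(=O)N(C(C)C)C(C)C | intermediate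
3 | (R)-1-lithio-4-methylpent-3-en-1-yl N,N-diisopropylcarbamate, (+)-sparteine complex (ligand not drawn) | CC(C)=CC[C@H](OC(=O)N(C(C)C)C(C)C)[Li] | intermediate
4 | lithium (R)-[1-(diisopropylcarbamoyloxy)-4-methylpent-3-en-1-yl](dimethylphenylsilyl)(pinacolato)borate | CC(C)=CC[C@H](OC(=O)N(C(C)C)C(C)C)[B-]1([Si](C)(C)c2ccccc2)OC(C)(C)C(C)(C)O1.[Li+] | intermediate
5 | (S)-2-[1-(dimethylphenylsilyl)-4-methylpent-3-en-1-yl]-4,4,5,5-tetramethyl-1,3,2-dioxaborolane | CC(C)=CC[C@@H]([Si](C)(C)c1ccccc1)B1OC(C)(C)C(C)(C)O1 | intermediate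
6 | geranyl acetate | CC(C)=CCC/C(C)=C/COC(C)=O | starting material
7 | 6,7-epoxygeranyl acetate (racemic) | CC1(C)OC1CC/C(C)=C/COC(C)=O | intermediate
8 | (E)-6,7-dihydroxy-3,7-dimethyloct-2-en-1-yl acetate (racemic) | CC(C)(O)C(O)CC/C(C)=C/COC(C)=O | intermediate
9 | (E)-3-methyl-6-oxohex-2-en-1-yl acetate | O=CCC/C(C)=C/COC(C)=O | intermediate
10 | (E)-6-hydroxy-4-methylhex-4-enal | O=CCC/C(C)=C/CO | intermediate
11 | (E)-3-methylhept-2-en-6-yn-1-ol | C#CCC/C(C)=C/CO | intermediate
12 | dilithium salt of 11 (lithium alkoxide and lithium acetylide) | [Li]C#CCC/C(C)=C/CO[Li] | intermediate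
13 | (E)-3-methyloct-2-en-6-yn-1-ol | CC#CCC/C(C)=C/CO | intermediate
14 | C15 alkenyl(chloro)zirconocene, zirconium trans to C13, with the C9 oxygen as chlorozirconocene alkoxide | C/C(=C\CC/C(C)=C/CO[Zr](Cl)(C1C=CC=C1)C1C=CC=C1)[Zr](Cl)(C1C=CC=C1)C1C=CC=C1 | intermediate
15 | (2E,6E)-7-iodo-3-methylocta-2,6-dien-1-ol | C/C(I)=C\CC/C(C)=C/CO | intermediate
16 | (2E,6E)-7-iodo-3-methylocta-2,6-dienal | C/C(I)=C\CC/C(C)=C/C=O | intermediate
17 | (3E,7E)-8-iodo-4-methylnona-1,3,7-triene | C/C(I)=C\CC/C(C)=C/C=C | intermediate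
18 | C15 alkenyllithium from 17, lithium trans to C13 | C/C([Li])=C\CC/C(C)=C/C=C | intermediate
19 | lithium alkenyl(α-silylalkyl)(pinacolato)borate, boron trans to C13 | CC(C)=CC[C@@H]([Si](C)(C)c1ccccc1)[B-]1(OC(C)(C)C(C)(C)O1)/C(C)=C/CC/C(C)=C/C=C.[Li+] | intermediate
20 | C14-iodo C15-boronic ester, anti adduct (one of two C14/C15 diastereomers drawn; both give the same Z olefin) | CC(C)=CC[C@@H]([Si](C)(C)c1ccccc1)[C@](C)(B1OC(C)(C)C(C)(C)O1)[C@@H](I)CC/C(C)=C/C=C | intermediate
21 | [(3E,7Z,9R)-4,8,12-trimethyltrideca-1,3,7,11-tetraen-9-yl]dimethyl(phenyl)silane | CC(C)=CC[C@@H]([Si](C)(C)c1ccccc1)/C(C)=C\CC/C(C)=C/C=C | intermediate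
22 | neryl acetate | CC(C)=CCC/C(C)=C\COC(C)=O | starting material
23 | 6,7-epoxyneryl acetate (racemic) | CC1(C)OC1CC/C(C)=C\COC(C)=O | intermediate
24 | (Z)-6,7-dihydroxy-3,7-dimethyloct-2-en-1-yl acetate (racemic) | CC(C)(O)C(O)CC/C(C)=C\COC(C)=O | intermediate
25 | (Z)-3-methyl-6-oxohex-2-en-1-yl acetate | O=CCC/C(C)=C\COC(C)=O | intermediate
26 | methyl (2Z,6Z)-8-acetoxy-2-bromo-6-methylocta-2,6-dienoate | COC(=O)/C(Br)=C/CC/C(C)=C\COC(C)=O | intermediate
27 | methyl (2Z,6Z)-2-bromo-8-hydroxy-6-methylocta-2,6-dienoate | COC(=O)/C(Br)=C/CC/C(C)=C\CO | intermediate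
28 | C8 B-alkyl-9-BBN derivative of 21 | CC(C)=CC[C@@H]([Si](C)(C)c1ccccc1)/C(C)=C\CC/C(C)=C/CCB1C2CCCC1CCC2 | intermediate
29 | methyl (2Z,6E,10E,14Z,16R)-16-[dimethyl(phenyl)silyl]-1-hydroxy-3,11,15,19-tetramethylicosa-2,6,10,14,18-pentaene-7-carboxylate | CC(C)=CC[C@@H]([Si](C)(C)c1ccccc1)/C(C)=C\CC/C(C)=C/CC/C(C(=O)OC)=C\CC/C(C)=C\CO | intermediate
30 | methyl (2Z,6E,10E,14Z,16R)-1-(diethoxyphosphoryloxy)-16-[dimethyl(phenyl)silyl]-3,11,15,19-tetramethylicosa-2,6,10,14,18-pentaene-7-carboxylate | CC(C)=CC[C@@H]([Si](C)(C)c1ccccc1)/C(C)=C\CC/C(C)=C/CC/C(C(=O)OC)=C\CC/C(C)=C\COP(=O)(OCC)OCC | intermediate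
31 | (Z)-C1–C3 allyl cation, triflate ion pair | CC(C)=CC[C@@H]([Si](C)(C)c1ccccc1)/C(C)=C\CC/C(C)=C/CC/C(C(=O)OC)=C\CC/C(C)=C\[CH2+].[O-]S(=O)(=O)C(F)(F)F | intermediate
32 | macrocyclic C15 cation with β-silicon at C16, triflate ion pair | CC(C)=CC[C@@H]([Si](C)(C)c1ccccc1)[C+](C)[C@H]1C/C=C(/C)CC/C=C(/C(=O)OC)CC/C=C(\C)CC1.[O-]S(=O)(=O)C(F)(F)F | intermediate
33 | methyl (2Z,6E,10E,14R)-3,11-dimethyl-14-[(2E)-6-methylhepta-2,5-dien-2-yl]cyclotetradeca-2,6,10-triene-7-carboxylate (target numbering) | CC(C)=CC/C=C(\C)[C@H]1C/C=C(/C)CC/C=C(/C(=O)OC)CC/C=C(\C)CC1 | intermediate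
34 | CNP0355114.1, [(2Z,6E,10E,14R)-3,11-dimethyl-14-[(2E)-6-methylhepta-2,5-dien-2-yl]cyclotetradeca-2,6,10-trien-7-yl]methanol (target numbering) | CC(C)=CC/C=C(\C)[C@H]1C/C=C(/C)CC/C=C(/CO)CC/C=C(\C)CC1 | target

## Count and risks

Total step count: 18.

Longest linear sequence: 12 steps, from geranyl acetate 6 through steps 3–10 and 15–18.

**Step 17 (new method).**

What may go wrong:
- After ionisation, proton loss from the allyl cation or rotation of the cation from Z to E may outrun the entropically costly 14-membered closure. Capture by C10=C11 and allylation between two molecules are further competitors.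
- A closure through a less ordered conformer would erode the transfer of chirality from C16 to C14.

The fallback sets out from 27 and 21 and comes back at 33. It makes the C1–C14 bond between two molecules and closes the ring at C7–C8 with palladium.
- Corey–Kim chlorination of 27 (NCS, Me2S, CH2Cl2, −20 °C) should give methyl (2Z,6Z)-2-bromo-8-chloro-6-methylocta-2,6-dienoate F1.
- F1 is then allylated by 21 under ZnCl2·OEt2 catalysis (CH2Cl2, −78 °C). This is the known Lewis-acid coupling of allyl chlorides with allylsilanes and is subject to the same anti-SE2' control. It should give methyl (2Z,6Z,9R,10E)-2-bromo-6,10,14-trimethyl-9-[(3E)-3-methylhexa-3,5-dien-1-yl]pentadeca-2,6,10,13-tetraenoate F2.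
- 9-BBN adds to the terminal vinyl group to give the B-alkyl-9-BBN derivative F3.
- A macrocyclic B-alkyl Suzuki–Miyaura coupling (PdCl2(dppf), AsPh3, Cs2CO3, DMF/THF/H2O, high dilution) joins C8 to C7 with retention and delivers 33.

**Step 10.**

What may go wrong:
- Ate-complex formation at the hindered α-silyl boron may be slow.
- Iodine may attack the diene or iododesilylate the electron-rich allylsilane as it forms.
- An incompletely anti elimination would erode the olefin geometry.

The fallback sets out from 9 (with 5) and comes back at 21. It uses the geometric isomer of the alkenyl halide and an iodine-free syn-elimination manifold.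
- Wittig olefination of 9 with the α-iodoethylidene ylide (EtPPh3I, n-BuLi, I2, NaN(SiMe3)2, THF, −78 °C) should give (2E,6Z)-7-iodo-3-methylocta-2,6-dien-1-yl acetate F4.
- K2CO3/MeOH gives (2E,6Z)-7-iodo-3-methylocta-2,6-dien-1-ol F5.
- MnO2 gives (2E,6Z)-7-iodo-3-methylocta-2,6-dienal F6.
- Wittig methylenation gives (3E,7Z)-8-iodo-4-methylnona-1,3,7-triene F7.
- t-BuLi converts F7 into the alkenyllithium with lithium cis to C13 F8, which adds to 5 to give the alkenylboronate complex with boron cis to C13 F9.
- PhSeCl (−78 °C) triggers the anti 1,2-shift and gives the C14-phenylselanyl C15-boronic ester F10.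
- Oxidation with mCPBA at −78 °C and syn elimination of boron and selenoxide retain the geometry, so C16 ends cis to C13 and 21 results.

**Step 15.**

What may go wrong:
- Hydroboration may not be fully selective for C8=C9 among five C=C bonds.
- β-Hydride elimination or protodeboronation may occur at the alkylpalladium stage.
- Zerovalent palladium, helped by boron, may ionise the free allylic alcohol.

The fallback sets out from 28 (with 25) and comes back at 29. It builds C6=C7 by a Wittig reaction instead of building C7–C8 by cross-coupling.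
- Oxidation of 28 (NaBO3·4H2O, THF/H2O) gives (3E,7Z,9R)-9-(dimethylphenylsilyl)-4,8,12-trimethyltrideca-3,7,11-trien-1-ol F11.
- An Appel reaction (PPh3, I2, imidazole, premixed) gives [(3E,7Z,9R)-1-iodo-4,8,12-trimethyltrideca-3,7,11-trien-9-yl]dimethyl(phenyl)silane F12.
- C-alkylation of Ph3P=CHCO2Me (2 equiv, MeCN, reflux, transylidation) gives methyl (5E,9Z,11R)-11-(dimethylphenylsilyl)-6,10,14-trimethyl-2-(triphenylphosphoranylidene)pentadeca-5,9,13-trienoate F13.
- An E-selective Wittig reaction of F13 with aldehyde 25 (toluene, 90 °C) gives methyl (2Z,6E,10E,14Z,16R)-1-acetoxy-16-(dimethylphenylsilyl)-3,11,15,19-tetramethylicosa-2,6,10,14,18-pentaene-7-carboxylate F14.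
- K2CO3/MeOH removes the acetate and gives 29.

## Further compounds

F1 | step 17 | methyl (2Z,6Z)-2-bromo-8-chloro-6-methylocta-2,6-dienoate | COC(=O)/C(Br)=C/CC/C(C)=C\CCl
F2 | step 17 | methyl (2Z,6Z,9R,10E)-2-bromo-6,10,14-trimethyl-9-[(3E)-3-methylhexa-3,5-dien-1-yl]pentadeca-2,6,10,13-tetraenoate | CC(C)=CC/C=C(\C)[C@@H](C/C=C(/C)CC/C=C(\Br)C(=O)OC)CC/C(C)=C/C=C
F3 | step 17 | B-alkyl-9-BBN derivative of F2 (boron at C8) | CC(C)=CC/C=C(\C)[C@@H](C/C=C(/C)CC/C=C(\Br)C(=O)OC)CC/C(C)=C/CCB1C2CCCC1CCC2
F4 | step 10 | (2E,6Z)-7-iodo-3-methylocta-2,6-dien-1-yl acetate | C/C(I)=C/CC/C(C)=C/COC(C)=O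
F5 | step 10 | (2E,6Z)-7-iodo-3-methylocta-2,6-dien-1-ol | C/C(I)=C/CC/C(C)=C/CO
F6 | step 10 | (2E,6Z)-7-iodo-3-methylocta-2,6-dienal | C/C(I)=C/CC/C(C)=C/C=O
F7 | step 10 | (3E,7Z)-8-iodo-4-methylnona-1,3,7-triene | C/C(I)=C/CC/C(C)=C/C=C
F8 | step 10 | alkenyllithium from F7, lithium cis to C13 | C/C([Li])=C/CC/C(C)=C/C=C
F9 | step 10 | lithium alkenyl(α-silylalkyl)(pinacolato)borate, boron cis to C13 | CC(C)=CC[C@@H]([Si](C)(C)c1ccccc1)[B-]1(OC(C)(C)C(C)(C)O1)/C(C)=C\CC/C(C)=C/C=C.[Li+]
F10 | step 10 | C14-phenylselanyl C15-boronic ester, anti adduct (one of two diastereomers drawn) | CC(C)=CC[C@@H]([Si](C)(C)c1ccccc1)[C@](C)(B1OC(C)(C)C(C)(C)O1)[C@H]([Se]c1ccccc1)CC/C(C)=C/C=C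
F11 | step 15 | (3E,7Z,9R)-9-(dimethylphenylsilyl)-4,8,12-trimethyltrideca-3,7,11-trien-1-ol | CC(C)=CC[C@@H]([Si](C)(C)c1ccccc1)/C(C)=C\CC/C(C)=C/CCO
F12 | step 15 | [(3E,7Z,9R)-1-iodo-4,8,12-trimethyltrideca-3,7,11-trien-9-yl]dimethyl(phenyl)silane | CC(C)=CC[C@@H]([Si](C)(C)c1ccccc1)/C(C)=C\CC/C(C)=C/CCI
F13 | step 15 | methyl (5E,9Z,11R)-11-(dimethylphenylsilyl)-6,10,14-trimethyl-2-(triphenylphosphoranylidene)pentadeca-5,9,13-trienoate | CC(C)=CC[C@@H]([Si](C)(C)c1ccccc1)/C(C)=C\CC/C(C)=C/CCC(C(=O)OC)=P(c1ccccc1)(c1ccccc1)c1ccccc1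
F14 | step 15 | methyl (2Z,6E,10E,14Z,16R)-1-acetoxy-16-(dimethylphenylsilyl)-3,11,15,19-tetramethylicosa-2,6,10,14,18-pentaene-7-carboxylate | CC(C)=CC[C@@H]([Si](C)(C)c1ccccc1)/C(C)=C\CC/C(C)=C/CC/C(C(=O)OC)=C\CC/C(C)=C\COC(C)=O
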